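**Retrosynthetic overview**
- Feature: in the hydroxyquinone ring (C1'–C6'; C1' on the drimane C11 methylene, OH on C2', C=O at C3' and C6', CH2OH on C4'), carbons C1', C6' and C5' are the side-chain carbons C12, C13 and C16 of (+)-manool 1. They survive in its degradation product, methyl ketone 2. The missing C2', C3', C4' and the CH2OH carbon are the four carbons of dimethyl fumarate 3.
- Disconnections: the hydroxyquinone goes back by Teuber oxidation to a 2-alkyl-5-(hydroxymethyl)resorcinol whose two free ring positions are equivalent. Ester reduction and dehydrogenation lead back to a 4-alkyl-3,5-dioxocyclohexanecarboxylate, which is cut at C1'–C2' (Dieckmann) and C5'–C4' (Michael) to 2 + 3.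
- Ring order: rings A and B, C5, C9, C10 and the exocyclic 8(12) alkene are bought with 1. The only ring made is the six-membered carbocycle, closed in step 2, aromatised in steps 3 and 4, and oxidised last.

Key step: step 2

Assumption: (+)-manool is used as the (5S,9S,10S,13R) enantiomer, which carries the three ring stereocentres of the target unchanged.
Remark on names: "drim-8(12)-en-11-yl" is the [(1S,4aS,8aS)-5,5,8a-trimethyl-2-methylidenedecahydronaphthalen-1-yl]methyl group, so C11 is the CH2 that carries the new ring.

**Step 1**
Reactants: 1 (+)-manool, (13R)-labda-8(17),14-dien-13-ol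
Product: 2 14,15-dinorlabd-8(17)-en-13-one, i.e. 1-(drim-8(12)-en-11-yl)propan-2-one
Conditions: KMnO4 (4 equiv, in portions), acetone–H2O, 0 °C to rt
Reagents that add atoms: none
Why: Permanganate degradation of the allylic tertiary carbinol, in which the monosubstituted vinyl group is hydroxylated and the resulting 13,14,15-triol is cleaved twice so that C14 and C15 leave as carbonate and the original hydroxyl oxygen becomes the ketone, while the hindered 1,1-disubstituted ring alkene next to the quaternary C10 reacts more slowly and C5, C9 and C10 are untouched.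

**Step 2**
Reactants: 2 14,15-dinorlabd-8(17)-en-13-one; 3 dimethyl fumarate
Product: 5 methyl 4-(drim-8(12)-en-11-yl)-3,5-dioxocyclohexane-1-carboxylate, via Michael adduct 4 (not isolated)
Conditions: 2 added to LiN(iPr)2 (1.05 equiv), THF, −78 °C; 3 (1.0 equiv) added slowly, −78 °C; then NaOMe (2 equiv), MeOH, −78 °C to 65 °C; 1 M HCl to pH 3 at 0 °C
Reagents that add atoms: none
Why: The kinetic lithium enolate of 2, formed at the C16 methyl (the future C5') by the bulky amide at −78 °C, adds in conjugate fashion to fumarate 3 and forms C5'–C4', giving the acetonylsuccinate 4 as its ester enolate. Under sodium methoxide the enolates equilibrate, and the C12 (future C1') enolate attacks the ester on the CH2 arm in a Dieckmann (intramolecular Claisen) condensation that forms C1'–C2' and closes the six-membered ring in a 6-exo-trig mode. The closest known reaction type is the Michael addition of a ketone to a maleate or fumarate followed by base cyclisation of the acetonylsuccinate to a 3,5-dioxocyclohexanecarboxylate. No stereocentre of the target is made: C4' and C1' of 5 form without control and both become sp2 carbons on aromatisation, while C5, C9 and C10 are out of reach of the base. The step needs deprotonation at the methyl rather than the more substituted C12 methylene, which the kinetic conditions secure, and six- over five-membered closure, which is secured because all Claisen closures are reversible in methanol and only the unstrained cyclohexane-1,3-dione is withdrawn as its stable enolate.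

**Step 3**
Reactants: 5 methyl 4-(drim-8(12)-en-11-yl)-3,5-dioxocyclohexane-1-carboxylate
Product: 6 methyl 4-(drim-8(12)-en-11-yl)-3,5-bis(trimethylsilyloxy)cyclohexa-2,4-diene-1-carboxylate
Conditions: TMSOTf (2.5 equiv), Et3N (3 equiv), Et2O, 0 °C to rt; pentane, filtration under argon, used crude
Reagents that add atoms: trimethylsilyl trifluoromethanesulfonate, C[Si](C)(C)OS(=O)(=O)C(F)(F)F
Why: Double soft enolisation with a silyl triflate and an amine base is the standard route from a cyclic 1,3-dione to its 1,3-bis(silyloxy)-1,3-diene, the first silylation giving the vinylogous silyl ester and the second removing an α' proton (C5' or the equivalent C3'), while the methyl ester and the isolated alkene are left alone by the amine-buffered reagent.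

**Step 4**
Reactants: 6 methyl 4-(drim-8(12)-en-11-yl)-3,5-bis(trimethylsilyloxy)cyclohexa-2,4-diene-1-carboxylate
Product: 8 methyl 4-(drim-8(12)-en-11-yl)-3,5-dihydroxybenzoate, via aryl silyl ether 7 (not isolated)
Conditions: Pd(OAc)2 (1.1 equiv), MeCN, rt; filtration through Celite; then MeOH, rt
Reagents that add atoms: none
Why: Saegusa–Ito oxidation, in which divalent palladium attacks the terminal diene carbon C5', Me3SiOAc is lost, β-hydride elimination of H–C4' releases zerovalent palladium and a cyclohexa-2,5-dienone that tautomerises to the phenol 7, and the remaining aryl silyl ether is methanolysed by the acetic acid already present.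

**Step 5**
Reactants: 8 methyl 4-(drim-8(12)-en-11-yl)-3,5-dihydroxybenzoate
Product: 9 2-(drim-8(12)-en-11-yl)-5-(hydroxymethyl)benzene-1,3-diol
Conditions: LiAlH4 (4 equiv), THF, 0 °C to 65 °C; aq. KNaC4H4O6 work-up
Reagents that add atoms: none
Why: LiAlH4 reduction of an aryl ester, in which the two phenols are first deprotonated (hence the excess hydride), the meta-phenoxides do not deactivate the ester enough to stop reduction at reflux, and the unactivated exocyclic alkene is inert to hydride.

**Step 6**
Reactants: 9 2-(drim-8(12)-en-11-yl)-5-(hydroxymethyl)benzene-1,3-diol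
Product: 10 tauranin, 2-(drim-8(12)-en-11-yl)-3-hydroxy-5-(hydroxymethyl)cyclohexa-2,5-diene-1,4-dione
Conditions: ON(SO3K)2 (2.5 equiv), aq. KH2PO4 (pH 6), acetone–H2O, 0 °C to rt; then dilute HCl to pH 3
Reagents that add atoms: dipotassium nitrosodisulfonate ON(SO3K)2, [K+].[K+].[O]N(S(=O)(=O)[O-])S(=O)(=O)[O-]
Why: Teuber oxidation, in which the nitroxide abstracts a phenolic hydrogen, a second radical couples through oxygen at the free position para to that hydroxyl (C3', also ortho to the other hydroxyl) and loss of HN(SO3K)2 gives the 2-hydroxy-1,4-benzoquinone; the two free ring positions of 9 lead to the same hydroxyquinone, and the alkene and the primary alcohol are not attacked by this reagent.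

**Compound list**
1 | (+)-manool, (5S,9S,10S,13R)-labda-8(17),14-dien-13-ol | C=C1CC[C@H]2C(C)(C)CCC[C@]2(C)[C@H]1CC[C@@](C)(O)C=C | starting material
2 | 14,15-dinorlabd-8(17)-en-13-one, 1-(drim-8(12)-en-11-yl)propan-2-one (5S,9S,10S) | C=C1CC[C@H]2C(C)(C)CCC[C@]2(C)[C@H]1CCC(C)=O | intermediate
3 | dimethyl fumarate, dimethyl (E)-but-2-enedioate | COC(=O)/C=C/C(=O)OC | starting material
4 | dimethyl 2-[3-(drim-8(12)-en-11-yl)-2-oxopropyl]butanedioate (both epimers at the succinate carbon) | C=C1CC[C@H]2C(C)(C)CCC[C@]2(C)[C@H]1CCC(=O)CC(CC(=O)OC)C(=O)OC | intermediate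
5 | methyl 4-(drim-8(12)-en-11-yl)-3,5-dioxocyclohexane-1-carboxylate (ring epimers and enol tautomers) | C=C1CC[C@H]2C(C)(C)CCC[C@]2(C)[C@H]1CC1C(=O)CC(C(=O)OC)CC1=O | intermediate
6 | methyl 4-(drim-8(12)-en-11-yl)-3,5-bis(trimethylsilyloxy)cyclohexa-2,4-diene-1-carboxylate (both epimers at C1 of the ring) | C=C1CC[C@H]2C(C)(C)CCC[C@]2(C)[C@H]1CC1=C(O[Si](C)(C)C)CC(C(=O)OC)C=C1O[Si](C)(C)C | intermediate
7 | methyl 4-(drim-8(12)-en-11-yl)-3-hydroxy-5-(trimethylsilyloxy)benzoate | C=C1CC[C@H]2C(C)(C)CCC[C@]2(C)[C@H]1Cc1c(O)cc(C(=O)OC)cc1O[Si](C)(C)C | intermediate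
8 | methyl 4-(drim-8(12)-en-11-yl)-3,5-dihydroxybenzoate | C=C1CC[C@H]2C(C)(C)CCC[C@]2(C)[C@H]1Cc1c(O)cc(C(=O)OC)cc1O | intermediate
9 | 2-(drim-8(12)-en-11-yl)-5-(hydroxymethyl)benzene-1,3-diol | C=C1CC[C@H]2C(C)(C)CCC[C@]2(C)[C@H]1Cc1c(O)cc(CO)cc1O | intermediate
10 | tauranin, 2-(drim-8(12)-en-11-yl)-3-hydroxy-5-(hydroxymethyl)cyclohexa-2,5-diene-1,4-dione (5S,9S,10S) | C=C1CC[C@H]2C(C)(C)CCC[C@]2(C)[C@H]1CC1=C(O)C(=O)C(CO)=CC1=O | target

**Total step count:** 6
**Longest linear sequence:** 6 steps (1 to 10)

**Steps most likely to fail**

1. Step 2. Proton exchange between the first-formed ester enolate and unreacted ketone can scramble the enolate regiochemistry, and the adduct enolate can add to a second fumarate (oligomerisation). Partial deprotonation at C12 would lead to a regioisomeric dione. The fallback sets out from 2 and comes back at 5. Ketone 2 is condensed with 1,1-dimethylhydrazine (EtOH, cat. AcOH, reflux) to the N,N-dimethylhydrazone F1. This is metalated with LiN(iPr)2 (THF, −78 °C), which takes place at the methyl group, and the azaenolate is added to 3 at −78 °C and quenched cold to give the hydrazone Michael adduct F2. Hydrolysis with aqueous oxalic acid/Et2O at rt releases the acetonylsuccinate 4, now isolated. NaOMe in MeOH at 65 °C then closes it to 5.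

2. Step 4. The palladium hydride formed in the β-hydride elimination may move the exocyclic 8(12) alkene into ring B, and palladation at C1' instead of C5' would lead to elimination toward C11. The fallback sets out from 5 and comes back at 8. The dianion of 5 (LiN(iPr)2, 2.2 equiv, THF, −78 to −30 °C) is selenated at the α' carbon with PhSeBr at −78 °C to give methyl 4-(drim-8(12)-en-11-yl)-3,5-dioxo-2-(phenylselanyl)cyclohexane-1-carboxylate F3. Oxidation with H2O2/pyridine in CH2Cl2 at 0 °C triggers selenoxide syn-elimination, and the resulting enedione tautomerises to the resorcinol 8.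

3. Step 6. The radical oxidation may stall, since a resorcinol is a less willing Teuber substrate than a para-activated phenol. The acidic hydroxyquinone and the benzylic alcohol may also be oxidised further or condense under the buffered conditions. The fallback sets out from 9 and comes back at 10. Azo coupling of 9 with one equivalent of 4-sulfobenzenediazonium (from sulfanilic acid, NaNO2, HCl; aq. Na2CO3, 0 °C) should give the 4-arylazo resorcinol F4. Reduction with Na2S2O4 (aq. NaOH/EtOH, 50 °C) gives the 4-aminoresorcinol F5, used at once. FeCl3 in cold dilute HCl oxidises it to the quinone imine, which hydrolyses to 10.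

**Further compounds**
F1 | step 2 | 14,15-dinorlabd-8(17)-en-13-one N,N-dimethylhydrazone | C=C1CC[C@H]2C(C)(C)CCC[C@]2(C)[C@H]1CCC(C)=NN(C)C
F2 | step 2 | dimethyl 2-[3-(drim-8(12)-en-11-yl)-2-(dimethylhydrazinylidene)propyl]butanedioate | C=C1CC[C@H]2C(C)(C)CCC[C@]2(C)[C@H]1CCC(=NN(C)C)CC(CC(=O)OC)C(=O)OC
F3 | step 4 | methyl 4-(drim-8(12)-en-11-yl)-3,5-dioxo-2-(phenylselanyl)cyclohexane-1-carboxylate | C=C1CC[C@H]2C(C)(C)CCC[C@]2(C)[C@H]1CC1C(=O)CC(C(=O)OC)C([Se]c2ccccc2)C1=O
F4 | step 6 | 4-[[3-(drim-8(12)-en-11-yl)-2,4-dihydroxy-6-(hydroxymethyl)phenyl]diazenyl]benzenesulfonic acid | C=C1CC[C@H]2C(C)(C)CCC[C@]2(C)[C@H]1Cc1c(O)cc(CO)c(/N=N/c2ccc(S(=O)(=O)O)cc2)c1O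
F5 | step 6 | 4-amino-2-(drim-8(12)-en-11-yl)-5-(hydroxymethyl)benzene-1,3-diol | C=C1CC[C@H]2C(C)(C)CCC[C@]2(C)[C@H]1Cc1c(O)cc(CO)c(N)c1O
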